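**Plan**

1. Retrosynthesis: the fourteen O–CH3 bonds are cut last. One C(aryl)–OH bond on each of rings A–G is then traced back to C(aryl)–CHO (sevenfold Dakin oxidation). The seven diaryl-ether C–O bonds are cut at the carbon that was a C–F ortho or para to that formyl group.
2. Feature used: with the rings lettered A (2,4,6-trihydroxyphenoxy end) to H (3,4,5-trihydroxyphenoxy end), every ring A–G has a hydroxyl-bearing carbon ortho (rings B, D, F) or para (rings A, C, E, F, G) to a carbon carrying a diaryl-ether oxygen. A formyl group on that carbon can first activate fluoride displacement and then be exchanged for OH.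
3. Forward: four allyl-protected fluorobenzaldehyde monomers (rings G/C, F, E, D/B) are made by regiochemically unambiguous steps. The E–D ether is made first as a dimer, so that no phenoxide ever sits ortho to a formyl-activated aryloxy group (no Smiles-type aryl shift).
4. The chain grows from 3,4,5-trimethoxyphenol (ring H) in the order G, F, E–D, C, B, A by alternating SNAr and palladium-catalysed deallylation; no ring is formed at any stage.
5. Sevenfold Dakin oxidation and global demethylation finish the route. The target has no stereocentre, so no stereochemistry has to be set.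

Key step: step 29

Assumption: the target is taken as drawn (achiral, 21 free hydroxyls); methyl ethers serve as spectator groups and allyl ethers as the temporary phenol protection, and the six starting materials 1, 8, 11, 18, 26 and 37 are taken to be purchasable.

**Monomer for rings G and C**

Step 1
Reactants: 1 2,3-difluoro-4-hydroxybenzaldehyde
Product: 2 4-(allyloxy)-2,3-difluorobenzaldehyde
Conditions: allyl bromide, K2CO3, DMF, rt
Reagents that add atoms: allyl bromide, C=CCBr
Why: Williamson O-alkylation of the acidic para-formyl phenoxide is fast at room temperature, where the phenoxide-deactivated fluorides are not displaced.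

Step 2
Reactants: 2 4-(allyloxy)-2,3-difluorobenzaldehyde
Product: 3 4-(allyloxy)-3-fluoro-2-methoxybenzaldehyde
Conditions: NaOMe (1.1 equiv), MeOH–THF, 0 °C to 40 °C
Reagents that add atoms: sodium methoxide, [Na+].[O-]C
Why: Nucleophilic aromatic substitution (SNAr) should take only the fluoride ortho to the formyl group, because the 3-fluoride is meta to it and merely raises the electrophilicity of C2.

Step 3
Reactants: 3 4-(allyloxy)-3-fluoro-2-methoxybenzaldehyde
Product: 5 4-(allyloxy)-3-fluoro-2-methoxyphenol, via aryl formate 4 (not isolated)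
Conditions: 30% aq. H2O2, H2SO4 (cat.), MeOH, rt
Reagents that add atoms: hydrogen peroxide, OO
Why: Acid-catalysed Dakin oxidation, in which the ortho-methoxy and para-allyloxy donors favour aryl migration in the Criegee adduct, the formate is methanolysed in the same pot and the allyl ether is inert to H2O2.

Step 4
Reactants: 5 4-(allyloxy)-3-fluoro-2-methoxyphenol
Product: 6 5-(allyloxy)-4-fluoro-2-hydroxy-3-methoxybenzaldehyde
Conditions: MgCl2, Et3N, (CH2O)n, MeCN, reflux
Reagents that add atoms: paraformaldehyde (as formaldehyde), C=O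
Why: Magnesium-mediated ortho-formylation (Casnati–Skattebøl) delivers formaldehyde inside the magnesium phenoxide chelate, and C6 is the only unsubstituted position ortho to the hydroxyl.

Step 5
Reactants: 6 5-(allyloxy)-4-fluoro-2-hydroxy-3-methoxybenzaldehyde
Product: 7 5-(allyloxy)-4-fluoro-2,3-dimethoxybenzaldehyde
Conditions: MeI, K2CO3, DMF, rt
Reagents that add atoms: iodomethane, CI
Why: Williamson methylation of the salicylaldehyde hydroxyl should proceed at room temperature, well below the temperature at which the phenoxide could displace the activated fluoride of a second molecule.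

**Monomer for ring F**

Step 6
Reactants: 8 2,6-difluoro-4-hydroxybenzaldehyde
Product: 9 4-(allyloxy)-2,6-difluorobenzaldehyde
Conditions: allyl bromide, K2CO3, DMF, rt
Reagents that add atoms: allyl bromide, C=CCBr
Why: Williamson O-alkylation of the para-formyl phenoxide, with the two equivalent fluorides left untouched at room temperature.

Step 7
Reactants: 9 4-(allyloxy)-2,6-difluorobenzaldehyde
Product: 10 4-(allyloxy)-2-fluoro-6-methoxybenzaldehyde
Conditions: NaOMe (1.0 equiv), MeOH, 0 °C to rt
Reagents that add atoms: sodium methoxide, [Na+].[O-]C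
Why: SNAr at one of two equivalent ortho-formyl fluorides, after which the new methoxy donor deactivates the ring so that monosubstitution should be clean.

**Monomer for ring E**

Step 8
Reactants: 11 2-fluoro-4-methoxyphenol
Product: 12 3-fluoro-2-hydroxy-5-methoxybenzaldehyde
Conditions: MgCl2, Et3N, (CH2O)n, MeCN, reflux
Reagents that add atoms: paraformaldehyde (as formaldehyde), C=O
Why: Casnati–Skattebøl ortho-formylation can only occur at C6, since the other ortho position carries fluorine and the chelate mechanism excludes meta or para attack.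

Step 9
Reactants: 12 3-fluoro-2-hydroxy-5-methoxybenzaldehyde
Product: 13 2-(allyloxy)-3-fluoro-5-methoxybenzaldehyde
Conditions: allyl bromide, K2CO3, DMF, 40 °C
Reagents that add atoms: allyl bromide, C=CCBr
Why: Williamson O-alkylation of the salicylaldehyde phenoxide, which fixes this oxygen as the later nucleophilic site of ring E.

Step 10
Reactants: 13 2-(allyloxy)-3-fluoro-5-methoxybenzaldehyde
Product: 15 2-(allyloxy)-3-fluoro-5-methoxyphenol, via aryl formate 14 (not isolated)
Conditions: 30% aq. H2O2, H2SO4 (cat.), MeOH, rt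
Reagents that add atoms: hydrogen peroxide, OO
Why: Acid-catalysed Dakin oxidation of an ortho-alkoxybenzaldehyde, where the ortho-allyloxy donor directs aryl rather than hydride migration and the formate is methanolysed in situ.

Step 11
Reactants: 15 2-(allyloxy)-3-fluoro-5-methoxyphenol
Product: 16 3-(allyloxy)-4-fluoro-2-hydroxy-6-methoxybenzaldehyde
Conditions: MgCl2, Et3N, (CH2O)n, MeCN, reflux
Reagents that add atoms: paraformaldehyde (as formaldehyde), C=O
Why: Casnati–Skattebøl ortho-formylation must go to C6 between hydroxyl and methoxy, the only free ortho position, which places the formyl group between two oxygens and para to fluorine.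

Step 12
Reactants: 16 3-(allyloxy)-4-fluoro-2-hydroxy-6-methoxybenzaldehyde
Product: 17 3-(allyloxy)-4-fluoro-2,6-dimethoxybenzaldehyde
Conditions: MeI, K2CO3, DMF, rt to 40 °C
Reagents that add atoms: iodomethane, CI
Why: Williamson methylation of the remaining chelated hydroxyl under conditions too mild for displacement of the para-formyl fluoride.

**Monomer for rings D and B**

Step 13
Reactants: 18 1-bromo-2-fluoro-3-methoxybenzene
Product: 20 3-bromo-4-fluoro-5-methoxyphenol, via aryl boronate 19 (not isolated)
Conditions: [Ir(OMe)(cod)]2 (cat.), 4,4'-di-tert-butyl-2,2'-bipyridine, pinacolborane, THF, 60 °C; then aq. KHSO5 (as 2KHSO5·KHSO4·K2SO4), acetone, rt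
Reagents that add atoms: potassium peroxymonosulfate, [K+].[O-]S(=O)(=O)OO
Why: Sterically controlled iridium-catalysed C–H borylation should select C5, the only C–H of this 1,2,3-trisubstituted arene without an ortho substituent, and the boronate is converted to the phenol by ipso-hydroxylation in the same flask.

Step 14
Reactants: 20 3-bromo-4-fluoro-5-methoxyphenol
Product: 21 1-(allyloxy)-3-bromo-4-fluoro-5-methoxybenzene
Conditions: allyl bromide, K2CO3, DMF, rt
Reagents that add atoms: allyl bromide, C=CCBr
Why: Williamson O-alkylation of a phenol on a ring that carries no activating group, so no competing substitution is expected.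

Step 15
Reactants: 21 1-(allyloxy)-3-bromo-4-fluoro-5-methoxybenzene
Product: 23 5-(allyloxy)-2-fluoro-3-methoxybenzaldehyde, via aryllithium 22 (not isolated)
Conditions: n-BuLi, THF, −78 °C; DMF, −78 °C to 0 °C; aq. NH4Cl
Reagents that add atoms: N,N-dimethylformamide, CN(C)C=O
Why: Bromine–lithium exchange at −78 °C is faster than ortho-deprotonation or loss of LiF from the ortho-fluoroaryllithium, which is then formylated by DMF (Bouveault aldehyde synthesis).

**E–D dimer**

Step 16
Reactants: 17 3-(allyloxy)-4-fluoro-2,6-dimethoxybenzaldehyde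
Product: 24 4-fluoro-3-hydroxy-2,6-dimethoxybenzaldehyde
Conditions: Pd(PPh3)4 (5 mol %), morpholine, THF, rt
Reagents that add atoms: none
Why: Tsuji–Trost deallylation, in which zerovalent palladium ionises the allyl aryl ether and morpholine traps the π-allyl complex, while at room temperature the amine should not displace the fluoride.

Step 17
Reactants: 24 4-fluoro-3-hydroxy-2,6-dimethoxybenzaldehyde; 23 5-(allyloxy)-2-fluoro-3-methoxybenzaldehyde
Product: 25 3-[4-(allyloxy)-2-formyl-6-methoxyphenoxy]-4-fluoro-2,6-dimethoxybenzaldehyde (E–D dimer)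
Conditions: 23 (2 equiv), Cs2CO3, DMSO, 90 °C
Reagents that add atoms: none
Why: SNAr of the ortho-formyl fluoride of 23 by the phenoxide of 24, whose own fluoride is switched off by the adjacent phenoxide oxygen, so the most congested ether is made while the nucleophilic oxygen is flanked only by methoxy and fluorine.

**Chain assembly**

Step 18
Reactants: 26 3,4,5-trimethoxyphenol; 7 5-(allyloxy)-4-fluoro-2,3-dimethoxybenzaldehyde
Product: 27 5-(allyloxy)-2,3-dimethoxy-4-(3,4,5-trimethoxyphenoxy)benzaldehyde (dimer H–G)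
Conditions: 7 (1.2 equiv), Cs2CO3, DMSO, 100 °C
Reagents that add atoms: none
Why: SNAr in which the cesium phenoxide adds para to the formyl group, whose carbonyl stabilises the Meisenheimer intermediate, and fluoride leaves.

Step 19
Reactants: 27 dimer H–G allyl ether
Product: 28 5-hydroxy-2,3-dimethoxy-4-(3,4,5-trimethoxyphenoxy)benzaldehyde
Conditions: Pd(PPh3)4 (5 mol %), morpholine, THF, rt
Reagents that add atoms: none
Why: Tsuji–Trost deallylation is neutral and leaves aldehyde, methyl ethers and the diaryl ether untouched.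

Step 20
Reactants: 28 dimer H–G phenol; 10 4-(allyloxy)-2-fluoro-6-methoxybenzaldehyde
Product: 29 4-(allyloxy)-2-methoxy-6-[5-formyl-3,4-dimethoxy-2-(3,4,5-trimethoxyphenoxy)phenoxy]benzaldehyde (trimer H–G–F)
Conditions: 10 (1.3 equiv), Cs2CO3, DMSO, 100 °C
Reagents that add atoms: none
Why: SNAr of the ortho-formyl fluoride by a phenoxide that is meta to its own formyl group and therefore still a good nucleophile, and whose neighbouring aryloxy ring (ring H) is unactivated, so no aryl shift can compete.

Step 21
Reactants: 29 trimer H–G–F allyl ether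
Product: 30 4-hydroxy-2-methoxy-6-[5-formyl-3,4-dimethoxy-2-(3,4,5-trimethoxyphenoxy)phenoxy]benzaldehyde
Conditions: Pd(PPh3)4 (5 mol %), morpholine, THF, rt
Reagents that add atoms: none
Why: Tsuji–Trost deallylation, here eased by the para-formyl group, which makes the phenoxide a better leaving group from the π-allyl precursor.

Step 22
Reactants: 30 trimer H–G–F phenol; 25 E–D dimer
Product: 31 pentamer H–G–F–E–D allyl ether (ring F oxygen of 30 bound to C4 of the ring E unit of 25 in place of fluorine)
Conditions: 25 (1.3 equiv), Cs2CO3, DMSO, 110 °C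
Reagents that add atoms: none
Why: SNAr at the single remaining fluoride, which is para to the ring E formyl group, by the para-formyl phenoxide of 30, a weaker nucleophile that is expected to need the higher temperature.

Step 23
Reactants: 31 pentamer allyl ether
Product: 32 pentamer phenol (ring D allyl ether of 31 cleaved to OH)
Conditions: Pd(PPh3)4 (5 mol %), morpholine, THF, rt
Reagents that add atoms: none
Why: Tsuji–Trost deallylation tolerates the four aldehydes and all ether links.

Step 24
Reactants: 32 pentamer phenol; 7 5-(allyloxy)-4-fluoro-2,3-dimethoxybenzaldehyde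
Product: 33 hexamer H–C allyl ether (ring D oxygen of 32 bound to C4 of a 5-(allyloxy)-2,3-dimethoxybenzaldehyde unit, ring C)
Conditions: 7 (1.5 equiv), Cs2CO3, DMSO, 100 °C
Reagents that add atoms: none
Why: SNAr by an unhindered phenoxide meta to its formyl group at the fluoride para to the formyl group of 7.

Step 25
Reactants: 33 hexamer allyl ether
Product: 34 hexamer phenol (ring C allyl ether of 33 cleaved to OH)
Conditions: Pd(PPh3)4 (5 mol %), morpholine, THF, rt
Reagents that add atoms: none
Why: Tsuji–Trost deallylation under neutral conditions.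

Step 26
Reactants: 34 hexamer phenol; 23 5-(allyloxy)-2-fluoro-3-methoxybenzaldehyde
Product: 35 heptamer H–B allyl ether (ring C oxygen of 34 bound to C2 of a 5-(allyloxy)-3-methoxybenzaldehyde unit, ring B)
Conditions: 23 (1.5 equiv), Cs2CO3, DMSO, 110 °C
Reagents that add atoms: none
Why: SNAr at the ortho-formyl fluoride, with the adjacent aryloxy group of the nucleophile attached to an unactivated carbon of ring D, so no Smiles-type migration can compete.

Step 27
Reactants: 35 heptamer allyl ether
Product: 36 heptamer phenol (ring B allyl ether of 35 cleaved to OH)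
Conditions: Pd(PPh3)4 (5 mol %), morpholine, THF, rt
Reagents that add atoms: none
Why: Tsuji–Trost deallylation under neutral conditions.

Step 28
Reactants: 36 heptamer phenol; 37 4-fluoro-3,5-dimethoxybenzaldehyde
Product: 38 heptaformyl tetradeca-O-methyl octamer (ring B oxygen of 36 bound to C4 of a 3,5-dimethoxybenzaldehyde unit, ring A)
Conditions: 37 (2 equiv), Cs2CO3, DMSO, 110 °C
Reagents that add atoms: none
Why: SNAr of the para-formyl fluoride by an unhindered phenoxide, the small fluorine being displaced despite its two ortho-methoxy neighbours.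

Step 29
Reactants: 38 heptaformyl tetradeca-O-methyl octamer
Product: 40 tetradeca-O-methyl heptaphenol, via heptaformate 39 (not isolated)
Conditions: mCPBA (10 equiv), CH2Cl2, 0 °C to rt; aq. Na2S2O3–NaHCO3 wash; then K2CO3, MeOH–THF, 0 °C, argon; dilute HCl
Reagents that add atoms: 3-chloroperoxybenzoic acid, O=C(OO)c1cccc(Cl)c1
Why: The peracid adds to each of the seven formyl carbonyls to give Criegee adducts, in which the electron-rich aryl group migrates from carbon to oxygen with loss of 3-chlorobenzoate, and the seven aryl formates are methanolysed once the excess oxidant has been destroyed. The closest known reaction type is the Dakin-type Baeyer–Villiger oxidation of alkoxy- and aryloxybenzaldehydes to phenols. No ring is closed and no stereocentre is created, so no closure mode or stereocontrol element is involved. The selectivity needed is aryl over hydride migration at all seven sites, and an oxygen donor ortho or para to every formyl carbon secures it: para-aryloxy in ring A, ortho-aryloxy in rings B and D, ortho-methoxy plus para-aryloxy in rings C and G, two ortho-methoxy groups plus para-aryloxy in ring E, and ortho-methoxy, ortho-aryloxy and para-aryloxy in ring F. Holding the new oxygens as formates until the peracid is quenched should shield the electron-rich phenols from quinone formation.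

Step 30
Reactants: 40 tetradeca-O-methyl heptaphenol
Product: 41 CNP0309601.0 (target, all 21 hydroxyls free)
Conditions: BBr3 (excess), CH2Cl2, −78 °C to rt; H2O, 0 °C; argon throughout
Reagents that add atoms: none
Why: Lewis-acid O-demethylation, in which BBr3 coordinates each methoxy oxygen and bromide removes the methyl group by SN2, a pathway closed to the diaryl-ether oxygens.

**Compound list**

1 | 2,3-difluoro-4-hydroxybenzaldehyde | O=Cc1ccc(O)c(F)c1F | starting material
2 | 4-(allyloxy)-2,3-difluorobenzaldehyde | C=CCOc1ccc(C=O)c(F)c1F | intermediate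
3 | 4-(allyloxy)-3-fluoro-2-methoxybenzaldehyde | C=CCOc1ccc(C=O)c(OC)c1F | intermediate
4 | 4-(allyloxy)-3-fluoro-2-methoxyphenyl formate | C=CCOc1ccc(OC=O)c(OC)c1F | intermediate (not isolated)
5 | 4-(allyloxy)-3-fluoro-2-methoxyphenol | C=CCOc1ccc(O)c(OC)c1F | intermediate
6 | 5-(allyloxy)-4-fluoro-2-hydroxy-3-methoxybenzaldehyde | C=CCOc1cc(C=O)c(O)c(OC)c1F | intermediate
7 | 5-(allyloxy)-4-fluoro-2,3-dimethoxybenzaldehyde (monomer for rings G and C) | C=CCOc1cc(C=O)c(OC)c(OC)c1F | intermediate
8 | 2,6-difluoro-4-hydroxybenzaldehyde | O=Cc1c(F)cc(O)cc1F | starting material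
9 | 4-(allyloxy)-2,6-difluorobenzaldehyde | C=CCOc1cc(F)c(C=O)c(F)c1 | intermediate
10 | 4-(allyloxy)-2-fluoro-6-methoxybenzaldehyde (monomer for ring F) | C=CCOc1cc(F)c(C=O)c(OC)c1 | intermediate
11 | 2-fluoro-4-methoxyphenol | COc1ccc(O)c(F)c1 | starting material
12 | 3-fluoro-2-hydroxy-5-methoxybenzaldehyde | COc1cc(F)c(O)c(C=O)c1 | intermediate
13 | 2-(allyloxy)-3-fluoro-5-methoxybenzaldehyde | C=CCOc1c(F)cc(OC)cc1C=O | intermediate
14 | 2-(allyloxy)-3-fluoro-5-methoxyphenyl formate | C=CCOc1c(F)cc(OC)cc1OC=O | intermediate (not isolated)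
15 | 2-(allyloxy)-3-fluoro-5-methoxyphenol | C=CCOc1c(F)cc(OC)cc1O | intermediate
16 | 3-(allyloxy)-4-fluoro-2-hydroxy-6-methoxybenzaldehyde | C=CCOc1c(F)cc(OC)c(C=O)c1O | intermediate
17 | 3-(allyloxy)-4-fluoro-2,6-dimethoxybenzaldehyde (monomer for ring E) | C=CCOc1c(F)cc(OC)c(C=O)c1OC | intermediate
18 | 1-bromo-2-fluoro-3-methoxybenzene | COc1cccc(Br)c1F | starting material
19 | 2-(3-bromo-4-fluoro-5-methoxyphenyl)-4,4,5,5-tetramethyl-1,3,2-dioxaborolane | COc1cc(B2OC(C)(C)C(C)(C)O2)cc(Br)c1F | intermediate (not isolated)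
20 | 3-bromo-4-fluoro-5-methoxyphenol | COc1cc(O)cc(Br)c1F | intermediate
21 | 1-(allyloxy)-3-bromo-4-fluoro-5-methoxybenzene | C=CCOc1cc(Br)c(F)c(OC)c1 | intermediate
22 | [5-(allyloxy)-2-fluoro-3-methoxyphenyl]lithium | [Li]c1cc(OCC=C)cc(OC)c1F | intermediate (not isolated)
23 | 5-(allyloxy)-2-fluoro-3-methoxybenzaldehyde (monomer for rings D and B) | C=CCOc1cc(C=O)c(F)c(OC)c1 | intermediate
24 | 4-fluoro-3-hydroxy-2,6-dimethoxybenzaldehyde | Oc1c(F)cc(OC)c(C=O)c1OC | intermediate
25 | 3-[4-(allyloxy)-2-formyl-6-methoxyphenoxy]-4-fluoro-2,6-dimethoxybenzaldehyde (E–D dimer) | C=CCOc3cc(C=O)c(Oc4c(F)cc(OC)c(C=O)c4OC)c(OC)c3 | intermediate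
26 | 3,4,5-trimethoxyphenol | COc1cc(O)cc(OC)c1OC | starting material
27 | 5-(allyloxy)-2,3-dimethoxy-4-(3,4,5-trimethoxyphenoxy)benzaldehyde (dimer H–G allyl ether) | C=CCOc6cc(C=O)c(OC)c(OC)c6Oc6cc(OC)c(OC)c(OC)c6 | intermediate
28 | 5-hydroxy-2,3-dimethoxy-4-(3,4,5-trimethoxyphenoxy)benzaldehyde (dimer H–G phenol) | Oc6cc(C=O)c(OC)c(OC)c6Oc6cc(OC)c(OC)c(OC)c6 | intermediate
29 | 4-(allyloxy)-2-methoxy-6-[5-formyl-3,4-dimethoxy-2-(3,4,5-trimethoxyphenoxy)phenoxy]benzaldehyde (trimer H–G–F allyl ether) | C=CCOc5cc(OC)c(C=O)c(Oc6cc(C=O)c(OC)c(OC)c6Oc6cc(OC)c(OC)c(OC)c6)c5 | intermediate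
30 | 4-hydroxy-2-methoxy-6-[5-formyl-3,4-dimethoxy-2-(3,4,5-trimethoxyphenoxy)phenoxy]benzaldehyde (trimer H–G–F phenol) | Oc5cc(OC)c(C=O)c(Oc6cc(C=O)c(OC)c(OC)c6Oc6cc(OC)c(OC)c(OC)c6)c5 | intermediate
31 | pentamer H–G–F–E–D allyl ether (25 with its fluorine replaced by the ring F phenol oxygen of 30) | C=CCOc3cc(C=O)c(Oc4c(Oc5cc(OC)c(C=O)c(Oc6cc(C=O)c(OC)c(OC)c6Oc6cc(OC)c(OC)c(OC)c6)c5)cc(OC)c(C=O)c4OC)c(OC)c3 | intermediate
32 | pentamer H–G–F–E–D phenol (31 with the ring D allyl ether cleaved to OH) | Oc3cc(C=O)c(Oc4c(Oc5cc(OC)c(C=O)c(Oc6cc(C=O)c(OC)c(OC)c6Oc6cc(OC)c(OC)c(OC)c6)c5)cc(OC)c(C=O)c4OC)c(OC)c3 | intermediate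
33 | hexamer H–C allyl ether (7 with its fluorine replaced by the ring D phenol oxygen of 32) | C=CCOc3cc(C=O)c(OC)c(OC)c3Oc3cc(C=O)c(Oc4c(Oc5cc(OC)c(C=O)c(Oc6cc(C=O)c(OC)c(OC)c6Oc6cc(OC)c(OC)c(OC)c6)c5)cc(OC)c(C=O)c4OC)c(OC)c3 | intermediate
34 | hexamer H–C phenol (33 with the ring C allyl ether cleaved to OH) | Oc3cc(C=O)c(OC)c(OC)c3Oc3cc(C=O)c(Oc4c(Oc5cc(OC)c(C=O)c(Oc6cc(C=O)c(OC)c(OC)c6Oc6cc(OC)c(OC)c(OC)c6)c5)cc(OC)c(C=O)c4OC)c(OC)c3 | intermediate
35 | heptamer H–B allyl ether (23 with its fluorine replaced by the ring C phenol oxygen of 34) | C=CCOc2cc(C=O)c(Oc3cc(C=O)c(OC)c(OC)c3Oc3cc(C=O)c(Oc4c(Oc5cc(OC)c(C=O)c(Oc6cc(C=O)c(OC)c(OC)c6Oc6cc(OC)c(OC)c(OC)c6)c5)cc(OC)c(C=O)c4OC)c(OC)c3)c(OC)c2 | intermediate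
36 | heptamer H–B phenol (35 with the ring B allyl ether cleaved to OH) | Oc2cc(C=O)c(Oc3cc(C=O)c(OC)c(OC)c3Oc3cc(C=O)c(Oc4c(Oc5cc(OC)c(C=O)c(Oc6cc(C=O)c(OC)c(OC)c6Oc6cc(OC)c(OC)c(OC)c6)c5)cc(OC)c(C=O)c4OC)c(OC)c3)c(OC)c2 | intermediate
37 | 4-fluoro-3,5-dimethoxybenzaldehyde (monomer for ring A) | COc1cc(C=O)cc(OC)c1F | starting material
38 | heptaformyl tetradeca-O-methyl octamer (37 with its fluorine replaced by the ring B phenol oxygen of 36; one CHO on each of rings A–G) | O=Cc1cc(OC)c(Oc2cc(C=O)c(Oc3cc(C=O)c(OC)c(OC)c3Oc3cc(C=O)c(Oc4c(Oc5cc(OC)c(C=O)c(Oc6cc(C=O)c(OC)c(OC)c6Oc6cc(OC)c(OC)c(OC)c6)c5)cc(OC)c(C=O)c4OC)c(OC)c3)c(OC)c2)c(OC)c1 | intermediate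
39 | heptaformate (each CHO of 38 replaced by OCHO) | O=COc1cc(OC)c(Oc2cc(OC=O)c(Oc3cc(OC=O)c(OC)c(OC)c3Oc3cc(OC=O)c(Oc4c(Oc5cc(OC)c(OC=O)c(Oc6cc(OC=O)c(OC)c(OC)c6Oc6cc(OC)c(OC)c(OC)c6)c5)cc(OC)c(OC=O)c4OC)c(OC)c3)c(OC)c2)c(OC)c1 | intermediate (not isolated)
40 | tetradeca-O-methyl heptaphenol (each CHO of 38 replaced by OH) | Oc1cc(OC)c(Oc2cc(O)c(Oc3cc(O)c(OC)c(OC)c3Oc3cc(O)c(Oc4c(Oc5cc(OC)c(O)c(Oc6cc(O)c(OC)c(OC)c6Oc6cc(OC)c(OC)c(OC)c6)c5)cc(OC)c(O)c4OC)c(OC)c3)c(OC)c2)c(OC)c1 | intermediate
41 | CNP0309601.0 | Oc1cc(O)c(Oc2cc(O)c(Oc3cc(O)c(O)c(O)c3Oc3cc(O)c(Oc4c(Oc5cc(O)c(O)c(Oc6cc(O)c(O)c(O)c6Oc6cc(O)c(O)c(O)c6)c5)cc(O)c(O)c4O)c(O)c3)c(O)c2)c(O)c1 | target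

**Step count and risks**

Total step count: 30. Longest linear sequence: 18 steps (steps 1–5, then 18–30).

Steps most likely to fail:

1. Step 22, slow substitution. The nucleophile is a phenoxide conjugated to a para-formyl group, and the fluoride sits on an electron-rich ring next to a bulky aryloxy group. Prolonged heating may therefore cause aryloxide exchange at the activated ether positions before the coupling is complete. The fallback sets out from 30. Both formyl groups are masked with ethylene glycol (TsOH, toluene, water removal) to give the bis(1,3-dioxolane) F1, whose phenoxide is no longer conjugated to a carbonyl and should be far more nucleophilic. F1 is coupled with 25 (Cs2CO3, DMSO) to the doubly masked pentamer allyl ether F2. Dilute HCl in THF then releases the two aldehydes, and the route is rejoined at 31.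

2. Step 29, over-oxidation. Once the formates are cleaved, the seven electron-rich phenols can be oxidised to quinones or coupled by residual peracid, or by air during the basic methanolysis. The fallback sets out from 38. The peracid oxidation is run as before, but after a reductive, non-basic work-up the heptaformate 39 is kept and treated directly with BBr3 in CH2Cl2. This cleaves the formate and methyl groups in one operation, so partially methylated phenols never meet base or oxidant. The route is rejoined at 41, and no new compound is formed (entry F0).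

3. Step 17, loss of chemoselectivity. The ring E fluoride of product 25 becomes para-formyl-activated as soon as the neighbouring oxygen is arylated, so the phenoxide of 24 may add to 25 and oligomerise. The fallback sets out from 17. Its formyl group is masked with ethylene glycol (TsOH, toluene) as the dioxolane F3, which is deallylated (Pd(PPh3)4, morpholine) to the phenol F4. With the ring E carbonyl masked, only the fluoride of 23 is activated, so coupling of F4 with 23 (Cs2CO3, DMSO) should give the diaryl ether F5 cleanly. Dilute HCl in THF unmasks the aldehyde, and the route is rejoined at 25.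

Further compounds
F0 | step 29 | none | none
F1 | step 22 | bis(1,3-dioxolane) of trimer phenol 30 (both CHO groups as 1,3-dioxolan-2-yl) | Oc5cc(OC)c(C7OCCO7)c(Oc6cc(C7OCCO7)c(OC)c(OC)c6Oc6cc(OC)c(OC)c(OC)c6)c5
F2 | step 22 | pentamer allyl ether 31 with the ring F and ring G formyl groups as 1,3-dioxolanes | C=CCOc3cc(C=O)c(Oc4c(Oc5cc(OC)c(C7OCCO7)c(Oc6cc(C7OCCO7)c(OC)c(OC)c6Oc6cc(OC)c(OC)c(OC)c6)c5)cc(OC)c(C=O)c4OC)c(OC)c3
F3 | step 17 | 2-[3-(allyloxy)-4-fluoro-2,6-dimethoxyphenyl]-1,3-dioxolane | C=CCOc1c(F)cc(OC)c(C2OCCO2)c1OC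
F4 | step 17 | 3-(1,3-dioxolan-2-yl)-6-fluoro-2,4-dimethoxyphenol | Oc1c(F)cc(OC)c(C2OCCO2)c1OC
F5 | step 17 | 5-(allyloxy)-2-[3-(1,3-dioxolan-2-yl)-6-fluoro-2,4-dimethoxyphenoxy]-3-methoxybenzaldehyde | C=CCOc3cc(C=O)c(Oc4c(F)cc(OC)c(C7OCCO7)c4OC)c(OC)c3
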